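## Retrosynthetic overview

1. Pestalone F ⇒ its tris(methoxymethyl) ether, so that one mild acidic global deprotection ends the route.
2. Aryl–prenyl bond ⇒ ketone-directed ortho-C–H prenylation of the prenyl-free keto aldehyde with 3-methylbuta-1,2-diene (proposed new step). The benzophenone carbonyl selects the single ortho C–H, which electrophilic prenylation cannot tell from the C–H between the two oxygens.
3. Keto aldehyde ⇒ hydroxy ketone (oxidation) ⇒ aryl–carbonyl bond, made from the ortho-lithiated ring A ether and a ring B phthalide.
4. Ring A piece ⇒ 3-methoxy-5-methylphenol (ortho-chlorination, MOM ether). Ring B phthalide ⇒ methyl 3,5-dihydroxybenzoate (Vilsmeier formylation, MOM ethers, reduction–lactonisation).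
5. Ring order: benzene rings A and B are bought intact. The only ring made is the temporary lactone ring C (step 3), opened again in the fragment union (step 6).

Assumption: the target SMILES has no stereocentre and no stereogenic double bond, so the compound is achiral; "single enantiomer" is taken to mean the one constitutional isomer drawn, and no stereocontrol is needed.

## Route

Step 1
Reactants: 1 methyl 3,5-dihydroxybenzoate
Product: 3 methyl 2-formyl-3,5-dihydroxybenzoate, via iminium salt 2 (not isolated)
Conditions: POCl3, DMF, MeCN, 0 °C → rt; then H2O, 50 °C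
Reagents that add atoms: N,N-dimethylformamide CN(C)C=O; water O
Why: Vilsmeier–Haack formylation goes ortho to one hydroxyl and para to the other (next to the ester) and not to the crowded carbon between the two hydroxyls, and the aryl iminium salt is hydrolysed to the aldehyde on aqueous work-up.

Step 2
Reactants: 3 methyl 2-formyl-3,5-dihydroxybenzoate
Product: 4 methyl 2-formyl-3,5-bis(methoxymethoxy)benzoate
Conditions: MOMCl (3 equiv), i-Pr2NEt, CH2Cl2, 0 → 40 °C
Reagents that add atoms: chloromethyl methyl ether COCCl
Why: Base-mediated O-alkylation (MOM ether formation) of both phenols gives acetals that survive hydride, organolithium and oxidation and come off with mild acid, unlike methyl ethers, which could not be removed next to the ring A methoxy group.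

Step 3
Reactants: 4 methyl 2-formyl-3,5-bis(methoxymethoxy)benzoate
Product: 6 phthalide 4,6-bis(methoxymethoxy)isobenzofuran-1(3H)-one, via hydroxy ester 5 (not isolated)
Conditions: NaBH4, MeOH/THF, 0 °C → rt
Reagents that add atoms: none
Why: Chemoselective borohydride reduction of the aldehyde in the presence of the ester, after which the benzylic alkoxide lactonises onto the ortho ester (intramolecular transesterification) with loss of methanol.

Step 4
Reactants: 7 3-methoxy-5-methylphenol
Product: 8 2-chloro-5-methoxy-3-methylphenol
Conditions: SO2Cl2 (1.0 equiv), 2,2,6,6-tetramethylpiperidine (5 mol %), toluene, 0 °C → rt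
Reagents that add atoms: sulfuryl chloride O=S(=O)(Cl)Cl
Why: Amine-catalysed ortho-selective electrophilic chlorination of a phenol (the N-chloroamine is delivered through a hydrogen bond to the OH), and of the two ortho carbons the one para to the methoxy group is the more electron-rich.

Step 5
Reactants: 8 2-chloro-5-methoxy-3-methylphenol
Product: 9 2-chloro-5-methoxy-1-(methoxymethoxy)-3-methylbenzene
Conditions: MOMCl, i-Pr2NEt, CH2Cl2, 0 °C → rt
Reagents that add atoms: chloromethyl methyl ether COCCl
Why: MOM ether formation protects the phenol and installs a strong directing group for the ortho-lithiation that follows.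

Step 6
Reactants: 9 2-chloro-5-methoxy-1-(methoxymethoxy)-3-methylbenzene; 6 phthalide 4,6-bis(methoxymethoxy)isobenzofuran-1(3H)-one
Product: 11 [3-chloro-6-methoxy-2-(methoxymethoxy)-4-methylphenyl][2-(hydroxymethyl)-3,5-bis(methoxymethoxy)phenyl]methanone, via aryllithium 10 (not isolated)
Conditions: 9 (1.2 equiv), n-BuLi, TMEDA, THF, −78 → 0 °C; then 6, THF, −78 → −20 °C; aq. NH4Cl
Reagents that add atoms: none
Why: Directed ortho-metalation occurs at the carbon flanked by OMOM and OMe (cooperative directing groups; no hydrogen ortho to chlorine, so no aryne), and nucleophilic acyl addition of the hindered aryllithium to the lactone gives a lithium lactolate that resists a second addition and opens to the hydroxy ketone on quench.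

Step 7
Reactants: 11 [3-chloro-6-methoxy-2-(methoxymethoxy)-4-methylphenyl][2-(hydroxymethyl)-3,5-bis(methoxymethoxy)phenyl]methanone
Product: 12 2-[3-chloro-6-methoxy-2-(methoxymethoxy)-4-methylbenzoyl]-4,6-bis(methoxymethoxy)benzaldehyde
Conditions: Dess–Martin periodinane (1.3 equiv), CH2Cl2, 0 °C → rt
Reagents that add atoms: none
Why: Dess–Martin oxidation turns the primary benzylic alcohol (also when it sits partly as the cyclic hemiketal) into the aldehyde under near-neutral conditions that leave MOM ethers, the aryl chloride and the ketone untouched.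

Step 8
Reactants: 12 2-[3-chloro-6-methoxy-2-(methoxymethoxy)-4-methylbenzoyl]-4,6-bis(methoxymethoxy)benzaldehyde
Product: 13 2-[3-chloro-6-methoxy-2-(methoxymethoxy)-4-methylbenzoyl]-4,6-bis(methoxymethoxy)-3-(3-methylbut-2-en-1-yl)benzaldehyde
Conditions: [Cp*Rh(MeCN)3](SbF6)2 (5 mol %), NaO2CCMe3 (20 mol %), Me3CCO2H (1 equiv), 3-methylbuta-1,2-diene (3 equiv), ClCH2CH2Cl, 60 °C, sealed tube
Reagents that add atoms: 3-methylbuta-1,2-diene C=C=C(C)C
Why: Proposed new method: ketone-directed ortho-C–H prenylation by redox-neutral hydroarylation of 1,1-dimethylallene; the cationic trivalent rhodium pivalate binds the benzophenone oxygen and cleaves the only ortho C–H of the diaryl ketone (the ring B C–H flanked by the carbonyl and an OMOM group; ring A has none) by carboxylate-assisted concerted metalation–deprotonation to a five-membered rhodacycle, the allene inserts through its unsubstituted terminal C=C so that the aryl group goes to CH2 and rhodium to the central carbon, and protonation of the alkenyl–rhodium bond by pivalic acid releases the linear prenyl arene and regenerates the catalyst (no oxidant, no stereocentre, and the product ketone, now flanked by four ortho substituents, twists and lets the metal go); the closest known reactions are amide- and N-heteroaryl-directed Cp*Rh- or Cp*Co-catalysed C–H hydroarylation of 1,1-disubstituted allenes, ketone-directed Cp*Rh ortho-C–H olefination and Murai-type Ru-catalysed ketone-directed ortho-alkylation, which to my knowledge have not been shown on a weakly coordinating, hindered, polyoxygenated 2-aroylbenzaldehyde.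

Step 9
Reactants: 13 2-[3-chloro-6-methoxy-2-(methoxymethoxy)-4-methylbenzoyl]-4,6-bis(methoxymethoxy)-3-(3-methylbut-2-en-1-yl)benzaldehyde
Product: 14 pestalone F 2-(3-chloro-2-hydroxy-6-methoxy-4-methylbenzoyl)-4,6-dihydroxy-3-(3-methylbut-2-en-1-yl)benzaldehyde
Conditions: 3 M aq. HCl, THF, 40 °C
Reagents that add atoms: none
Why: Acid-catalysed acetal hydrolysis removes all three aryl MOM ethers in a non-alcoholic medium (no acetal formation at the aldehyde) under conditions too mild to cleave the aryl methyl ether or to cyclise the prenyl group onto the neighbouring phenol.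

## Compound list

1 | methyl 3,5-dihydroxybenzoate | COC(=O)c1cc(O)cc(O)c1 | starting material
2 | [2,4-dihydroxy-6-(methoxycarbonyl)benzylidene]dimethyliminium chloride | COC(=O)c1cc(O)cc(O)c1C=[N+](C)C.[Cl-] | intermediate
3 | methyl 2-formyl-3,5-dihydroxybenzoate | COC(=O)c1cc(O)cc(O)c1C=O | intermediate
4 | methyl 2-formyl-3,5-bis(methoxymethoxy)benzoate | COC(=O)c1cc(OCOC)cc(OCOC)c1C=O | intermediate
5 | methyl 2-(hydroxymethyl)-3,5-bis(methoxymethoxy)benzoate | COC(=O)c1cc(OCOC)cc(OCOC)c1CO | intermediate
6 | 4,6-bis(methoxymethoxy)isobenzofuran-1(3H)-one | O=C1OCc2c1cc(OCOC)cc2OCOC | intermediate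
7 | 3-methoxy-5-methylphenol | COc1cc(C)cc(O)c1 | starting material
8 | 2-chloro-5-methoxy-3-methylphenol | COc1cc(C)c(Cl)c(O)c1 | intermediate
9 | 2-chloro-5-methoxy-1-(methoxymethoxy)-3-methylbenzene | COCOc1cc(OC)cc(C)c1Cl | intermediate
10 | [3-chloro-6-methoxy-2-(methoxymethoxy)-4-methylphenyl]lithium | [Li]c1c(OC)cc(C)c(Cl)c1OCOC | intermediate
11 | [3-chloro-6-methoxy-2-(methoxymethoxy)-4-methylphenyl][2-(hydroxymethyl)-3,5-bis(methoxymethoxy)phenyl]methanone | COCOc1cc(OCOC)c(CO)c(c1)C(=O)c1c(OC)cc(C)c(Cl)c1OCOC | intermediate
12 | 2-[3-chloro-6-methoxy-2-(methoxymethoxy)-4-methylbenzoyl]-4,6-bis(methoxymethoxy)benzaldehyde | COCOc1cc(OCOC)c(C=O)c(c1)C(=O)c1c(OC)cc(C)c(Cl)c1OCOC | intermediate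
13 | 2-[3-chloro-6-methoxy-2-(methoxymethoxy)-4-methylbenzoyl]-4,6-bis(methoxymethoxy)-3-(3-methylbut-2-en-1-yl)benzaldehyde | COCOc1cc(OCOC)c(C=O)c(C(=O)c2c(OC)cc(C)c(Cl)c2OCOC)c1CC=C(C)C | intermediate
14 | pestalone F, 2-(3-chloro-2-hydroxy-6-methoxy-4-methylbenzoyl)-4,6-dihydroxy-3-(3-methylbut-2-en-1-yl)benzaldehyde | COc1cc(C)c(Cl)c(O)c1C(=O)c1c(C=O)c(O)cc(O)c1CC=C(C)C | target

## Step count and risks

Total step count: 9. Longest linear sequence: 7 steps (steps 1, 2, 3, 6, 7, 8, 9 from compound 1).

Three steps most likely to fail:

**Step 8 (proposed new C–H prenylation).** Risks are slow metalation at the crowded C–H, competing activation of the formyl C–H, or acid-promoted side reactions of the allene. The fallback uses known chemistry only, sets out from phthalide 6 and comes back at 13. Bromination of 6 with NBS in MeCN goes ortho to the lactone carbonyl (para to one alkoxy group, ortho to the other, as with 3,5-dialkoxybenzoates) and gives 7-bromo-4,6-bis(methoxymethoxy)isobenzofuran-1(3H)-one F1. Stille coupling of F1 with Bu3SnCH2CH=CMe2 (Pd(PPh3)4 as the zerovalent palladium source, CsF, DMF, 90 °C) gives 4,6-bis(methoxymethoxy)-7-(3-methylbut-2-en-1-yl)isobenzofuran-1(3H)-one F2. Addition of aryllithium 10 (made from 9 as in step 6) to F2 gives [3-chloro-6-methoxy-2-(methoxymethoxy)-4-methylphenyl][2-(hydroxymethyl)-3,5-bis(methoxymethoxy)-6-(3-methylbut-2-en-1-yl)phenyl]methanone F3. Dess–Martin oxidation of F3 then delivers 13, and step 9 follows unchanged.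

**Step 6 (union of two hindered fragments).** The hindered aryllithium may deprotonate the lactone CH2 instead of adding, or add sluggishly. The fallback sets out from 6 and comes back at 12. Reduction of 6 with i-Bu2AlH (CH2Cl2, −78 °C) gives the lactol 4,6-bis(methoxymethoxy)-1,3-dihydroisobenzofuran-1-ol F4 (racemic). F4 is deprotonated with NaH so that it opens to the more electrophilic, non-enolisable hydroxy aldehyde alkoxide, and aryllithium 10 is added at −78 °C to give the racemic diol [3-chloro-6-methoxy-2-(methoxymethoxy)-4-methylphenyl][2-(hydroxymethyl)-3,5-bis(methoxymethoxy)phenyl]methanol F5. A double Swern oxidation ((COCl)2, DMSO, Et3N, −78 °C) activates both carbinols before base is added, which avoids lactol and phthalide formation, and gives keto aldehyde 12 directly.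

**Step 4 (site-selective chlorination).** The para-to-OH isomer or the isomer between OH and OMe could compete. The fallback swaps catalyst control for substrate control; it sets out from 7 and comes back at 8. Acetylation of 7 (Ac2O, pyridine) gives 3-methoxy-5-methylphenyl acetate F6, in which the acetoxy group is only a weak donor. Chlorination with NCS (MeCN, rt) is then steered by the methoxy group to its para position and gives 2-chloro-5-methoxy-3-methylphenyl acetate F7. Methanolysis (K2CO3, MeOH, rt) returns phenol 8.

## Further compounds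

F1 | step 8 | 7-bromo-4,6-bis(methoxymethoxy)isobenzofuran-1(3H)-one | O=C1OCc2c(OCOC)cc(OCOC)c(Br)c12
F2 | step 8 | 4,6-bis(methoxymethoxy)-7-(3-methylbut-2-en-1-yl)isobenzofuran-1(3H)-one | O=C1OCc2c(OCOC)cc(OCOC)c(CC=C(C)C)c12
F3 | step 8 | [3-chloro-6-methoxy-2-(methoxymethoxy)-4-methylphenyl][2-(hydroxymethyl)-3,5-bis(methoxymethoxy)-6-(3-methylbut-2-en-1-yl)phenyl]methanone | COCOc1cc(OCOC)c(CO)c(C(=O)c2c(OC)cc(C)c(Cl)c2OCOC)c1CC=C(C)C
F4 | step 6 | 4,6-bis(methoxymethoxy)-1,3-dihydroisobenzofuran-1-ol (racemic) | OC1OCc2c1cc(OCOC)cc2OCOC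
F5 | step 6 | [3-chloro-6-methoxy-2-(methoxymethoxy)-4-methylphenyl][2-(hydroxymethyl)-3,5-bis(methoxymethoxy)phenyl]methanol (racemic) | COCOc1cc(OCOC)c(CO)c(c1)C(O)c1c(OC)cc(C)c(Cl)c1OCOC
F6 | step 4 | 3-methoxy-5-methylphenyl acetate | COc1cc(C)cc(OC(C)=O)c1
F7 | step 4 | 2-chloro-5-methoxy-3-methylphenyl acetate | COc1cc(C)c(Cl)c(OC(C)=O)c1
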